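**Retrosynthetic overview**
- The strategy rests on the central oxolane (O1, C2 carrying ring B, C3, C4, C5 carrying ring A): the C3 and C4 methyls are cis to each other and trans to both aryl groups, so the two methyl carbons are brought in as the CH2–S–CH2 bridge of a thiolane fused across C3–C4.
- Disconnections, backwards: three O-benzyl groups; the C2–ring B bond (Friedel–Crafts arylation of the C2 oxocarbenium ion from lactol acetate 13 by arene 23); the two C–S bonds; the C3–CH2 and C4–CH2 bonds ([3+2] addition of a thiocarbonyl ylide to (S)-butenolide 7); the C3=C4 bond (ring-closing metathesis).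
- The (R) centre of the side chain in 23 comes from an Evans benzylation of an arylacetyl oxazolidinone, after which the acyl carbon is reduced to the methyl group.
- Ring order: lactone ring first (metathesis), thiolane second (cycloaddition, later opened by C–S hydrogenolysis); the oxolane of the target is the reduced lactone, and C5, fixed by enzymatic resolution, controls C4, C3 and C2 in turn.

Key step: step 5

Assumption: the oxolane is numbered O1, C2 (ring B, the 4-hydroxy-3-alkylphenyl group), C3, C4, C5 (ring A, the 4-hydroxyphenyl group); the anomeric centre of 12 and 13 is left undefined because both anomers give the same cation; 14 and 18 are taken as catalogue chemicals.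

**Route**

Step 1
Reactants: 1 4-(benzyloxy)benzaldehyde; 2 vinylmagnesium bromide
Product: 3 rac-1-[4-(benzyloxy)phenyl]prop-2-en-1-ol
Conditions: CH2=CHMgBr (1.2 equiv), THF, −78 → 0 °C; sat. aq NH4Cl
Reagents that add atoms: vinylmagnesium bromide 2, C=C[Mg]Br
Why: Grignard 1,2-addition of a vinyl nucleophile to a non-enolisable aryl aldehyde is fast and clean and creates the carbinol carbon (the later C5) as a racemate, which step 2 resolves.

Step 2
Reactants: 3 rac-1-[4-(benzyloxy)phenyl]prop-2-en-1-ol
Product: 4 (1S)-1-[4-(benzyloxy)phenyl]prop-2-en-1-ol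
Conditions: Novozym 435 (immobilised Candida antarctica lipase B), vinyl acetate (3 equiv), t-BuOMe, 30 °C, stopped just past half conversion; chromatography on Et3N-washed silica
Reagents that add atoms: none
Why: Lipase-catalysed kinetic resolution by irreversible transesterification: with aryl in the large pocket and vinyl in the medium pocket (as for 1-arylethanols) the enzyme should acylate the (R)-enantiomer, so the unreacted alcohol is the (S)-enantiomer that fixes C5.

Step 3
Reactants: 4 (1S)-1-[4-(benzyloxy)phenyl]prop-2-en-1-ol; 5 acryloyl chloride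
Product: 6 (1S)-1-[4-(benzyloxy)phenyl]prop-2-en-1-yl prop-2-enoate
Conditions: CH2=CHCOCl (1.3 equiv), Et3N (2 equiv), CH2Cl2, −20 → 0 °C
Reagents that add atoms: acryloyl chloride 5, C=CC(=O)Cl
Why: O-acylation of the secondary alcohol by an acid chloride under amine base leaves the C–O bond and hence the stereocentre untouched, and the cold basic medium keeps the electron-rich allylic benzylic ester from ionising.

Step 4
Reactants: 6 (1S)-1-[4-(benzyloxy)phenyl]prop-2-en-1-yl prop-2-enoate
Product: 7 (5S)-5-[4-(benzyloxy)phenyl]furan-2(5H)-one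
Conditions: second-generation Grubbs catalyst RuCl2(=CHPh)(H2IMes)(PCy3) (5 mol %), CH2Cl2 (0.01 M), 40 °C
Reagents that add atoms: none
Why: Ring-closing metathesis of the allyl acrylate closes the five-membered unsaturated lactone with loss of ethene, a standard entry to 5-substituted furan-2(5H)-ones that does not touch the C5 stereocentre.

Step 5
Reactants: 7 (5S)-5-[4-(benzyloxy)phenyl]furan-2(5H)-one; 8 chloromethyl (trimethylsilyl)methyl sulfide
Product: 10 (3S,3aS,6aR)-3-[4-(benzyloxy)phenyl]tetrahydro-1H-thieno[3,4-c]furan-1-one, via thiocarbonyl ylide 9 (not isolated)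
Conditions: CsF (4 equiv, dried), 8 (2.5 equiv, added over 6 h), MeCN, 0 °C → rt
Reagents that add atoms: chloromethyl (trimethylsilyl)methyl sulfide 8, C[Si](C)(C)CSCCl
Why: Fluoride attacks silicon of 8 and chloride leaves in a 1,3-elimination, which releases thioformaldehyde S-methylide 9, a symmetrical, non-stabilised thiocarbonyl ylide that adds through its two carbon termini across the electron-poor C3=C4 bond of 7 in a concerted, suprafacial 1,3-dipolar cycloaddition (dipole HOMO, lactone LUMO). The closest known reaction type is the [3+2] addition of this same ylide to unsaturated lactones, enones and acrylates, so only the substrate is new. The thiolane ring is closed by this intermolecular [3+2] cycloaddition, both C–CH2 bonds forming in one event, and because the dipolarophile is a cis ring alkene the new five-membered ring can only be cis-fused to the lactone. The two new stereocentres C3a and C6a (the later C4 and C3 of the oxolane) are set together, their mutual cis relation by the suprafacial mode of addition and their absolute sense by the C5 aryl group, which screens its own face of the flat butenolide so that the dipole enters anti to it. The step needs π-facial selectivity and retention of configuration at the acidic, doubly activated C5–H; the first is secured by the aryl group standing next to the reacting alkene, the second by keeping CsF as a suspension in MeCN at 0 °C and adding 8 slowly, so that the butenolide is trapped by the dipole faster than it can enolise, and the symmetry of the dipole removes any question of regiochemistry.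

Step 6
Reactants: 10 (3S,3aS,6aR)-3-[4-(benzyloxy)phenyl]tetrahydro-1H-thieno[3,4-c]furan-1-one
Product: 11 (3R,4S,5S)-5-[4-(benzyloxy)phenyl]-3,4-dimethyloxolan-2-one
Conditions: NiCl2·6H2O (6 equiv), NaBH4 (18 equiv, in portions), MeOH/THF 3:1, 0 °C; filtration through Celite
Reagents that add atoms: none
Why: Reductive desulfurisation: nickel boride formed in the flask from NiCl2 and NaBH4 should hydrogenolyse both C–S bonds of the thiolane, turning the two ring CH2 groups into the C3 and C4 methyls without touching a C–C stereocentre, while the aryl benzyl ether and, at 0 °C with short contact, the lactone are expected to survive.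

Step 7
Reactants: 11 (3R,4S,5S)-5-[4-(benzyloxy)phenyl]-3,4-dimethyloxolan-2-one
Product: 12 (3R,4S,5S)-5-[4-(benzyloxy)phenyl]-3,4-dimethyloxolan-2-ol (both anomers)
Conditions: i-Bu2AlH (1.1 equiv), CH2Cl2, −78 °C; aq potassium sodium tartrate
Reagents that add atoms: none
Why: Partial reduction of a γ-lactone with DIBAL-H at −78 °C stops at the lactol because the tetrahedral aluminium alkoxide is stable until work-up; C3, C4 and C5 are not affected and the new anomeric centre is of no consequence.

Step 8
Reactants: 12 (3R,4S,5S)-5-[4-(benzyloxy)phenyl]-3,4-dimethyloxolan-2-ol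
Product: 13 (3R,4S,5S)-5-[4-(benzyloxy)phenyl]-3,4-dimethyloxolan-2-yl acetate (both anomers)
Conditions: Ac2O, pyridine, DMAP (cat.), CH2Cl2, 0 °C → rt
Reagents that add atoms: acetic anhydride, CC(=O)OC(C)=O
Why: Acetylation of the anomeric hydroxyl under basic conditions installs a leaving group that BF3 can ionise, with no acid present that could open the benzylic C5–O bond.

Step 9
Reactants: 14 [2-(benzyloxy)phenyl]acetic acid; 15 (4R)-4-benzyl-1,3-oxazolidin-2-one
Product: 17 (4R)-4-benzyl-3-{[2-(benzyloxy)phenyl]acetyl}-1,3-oxazolidin-2-one, via mixed pivalic anhydride 16 (not isolated)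
Conditions: t-BuCOCl (1.05 equiv), Et3N (2.5 equiv), THF, −20 °C; then 15, LiCl (1.1 equiv), −20 °C → rt
Reagents that add atoms: (4R)-4-benzyl-1,3-oxazolidin-2-one 15, O=C1N[C@H](Cc2ccccc2)CO1
Why: N-Acylation of the oxazolidinone through the mixed pivalic anhydride with LiCl/Et3N activation attaches the auxiliary under mild conditions, attack occurring at the less hindered arylacetyl carbonyl of 16.

Step 10
Reactants: 17 (4R)-4-benzyl-3-{[2-(benzyloxy)phenyl]acetyl}-1,3-oxazolidin-2-one; 18 1-(benzyloxy)-4-(bromomethyl)benzene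
Product: 20 (4R)-4-benzyl-3-{(2R)-2-[2-(benzyloxy)phenyl]-3-[4-(benzyloxy)phenyl]propanoyl}-1,3-oxazolidin-2-one, via sodium Z-enolate 19 (not isolated)
Conditions: NaN(SiMe3)2 (1.1 equiv), THF, −78 °C; then 18 (1.5 equiv), −78 → −40 °C
Reagents that add atoms: 1-(benzyloxy)-4-(bromomethyl)benzene 18, BrCc1ccc(OCc2ccccc2)cc1
Why: Evans asymmetric alkylation: NaN(SiMe3)2 gives the chelated Z-enolate 19, whose face syn to the C4 benzyl group of the (R)-auxiliary is blocked, so the benzylic bromide enters from the opposite face and should set the (2R) centre that becomes the side-chain stereocentre.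

Step 11
Reactants: 20 (4R)-4-benzyl-3-{(2R)-2-[2-(benzyloxy)phenyl]-3-[4-(benzyloxy)phenyl]propanoyl}-1,3-oxazolidin-2-one
Product: 21 (2R)-2-[2-(benzyloxy)phenyl]-3-[4-(benzyloxy)phenyl]propan-1-ol
Conditions: LiBH4 (2 equiv), H2O (2 equiv), Et2O, 0 °C → rt
Reagents that add atoms: none
Why: Reductive cleavage of the N-acyl oxazolidinone with LiBH4 gives the primary alcohol and returns the auxiliary without enolisation, so the α-aryl stereocentre is kept.

Step 12
Reactants: 21 (2R)-2-[2-(benzyloxy)phenyl]-3-[4-(benzyloxy)phenyl]propan-1-ol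
Product: 22 (2R)-2-[2-(benzyloxy)phenyl]-3-[4-(benzyloxy)phenyl]propyl 4-methylbenzenesulfonate
Conditions: TsCl (1.3 equiv), Et3N, DMAP (cat.), CH2Cl2, 0 °C → rt
Reagents that add atoms: 4-methylbenzenesulfonyl chloride, Cc1ccc(cc1)S(=O)(=O)Cl
Why: Sulfonylation (tosylation) of the primary alcohol converts the hydroxyl into a leaving group under basic conditions that do not touch the adjacent stereocentre.

Step 13
Reactants: 22 (2R)-2-[2-(benzyloxy)phenyl]-3-[4-(benzyloxy)phenyl]propyl 4-methylbenzenesulfonate
Product: 23 1-(benzyloxy)-2-{(2R)-1-[4-(benzyloxy)phenyl]propan-2-yl}benzene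
Conditions: LiBHEt3 (3 equiv), THF, 0 °C → rt
Reagents that add atoms: none
Why: SN2 displacement of the primary tosylate by hydride from LiBHEt3 (Super-Hydride reduction) turns CH2OTs into the methyl group; the neighbouring stereocentre is not a reaction centre and stays (R), and benzyl ethers are inert to the reagent.

Step 14
Reactants: 13 (3R,4S,5S)-5-[4-(benzyloxy)phenyl]-3,4-dimethyloxolan-2-yl acetate; 23 1-(benzyloxy)-2-{(2R)-1-[4-(benzyloxy)phenyl]propan-2-yl}benzene
Product: 25 (2R,3R,4S,5S)-2-{4-(benzyloxy)-3-[(2R)-1-[4-(benzyloxy)phenyl]propan-2-yl]phenyl}-5-[4-(benzyloxy)phenyl]-3,4-dimethyloxolane, via oxocarbenium ion 24 (not isolated)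
Conditions: 23 (1.5 equiv), BF3·OEt2 (2 equiv), CH2Cl2, −78 → −30 °C
Reagents that add atoms: none
Why: BF3·OEt2 ionises the anomeric acetate to the cyclic oxocarbenium ion 24, which is captured in a Friedel–Crafts alkylation by the ether-activated ring of 23 at its free para position (the distal ring offers only positions ortho to oxygen), the arene entering C2 anti to the adjacent C3 methyl to set the 2,3-trans (2R) centre, the arrangement that should also be favoured thermodynamically if the benzylic C–O bonds equilibrate.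

Step 15
Reactants: 25 (2R,3R,4S,5S)-2-{4-(benzyloxy)-3-[(2R)-1-[4-(benzyloxy)phenyl]propan-2-yl]phenyl}-5-[4-(benzyloxy)phenyl]-3,4-dimethyloxolane
Product: 26 (2R,3R,4S,5S)-2-{4-hydroxy-3-[(2R)-1-(4-hydroxyphenyl)propan-2-yl]phenyl}-5-(4-hydroxyphenyl)-3,4-dimethyloxolane (CNP0232576.1)
Conditions: H2 (1 atm), 10% Pd/C, EtOAc/MeOH, rt, stopped when the last benzyl ether is consumed
Reagents that add atoms: none
Why: Catalytic hydrogenolysis over Pd/C cleaves the three O–CH2Ph bonds of the aryl benzyl ethers under neutral conditions at atmospheric pressure, where the more hindered secondary benzylic C–O bonds of the oxolane should react much more slowly, so all five stereocentres are carried into the target unchanged.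

**Compound list**
1 | 4-(benzyloxy)benzaldehyde | O=Cc1ccc(OCc2ccccc2)cc1 | starting material
2 | vinylmagnesium bromide | C=C[Mg]Br | starting material
3 | rac-1-[4-(benzyloxy)phenyl]prop-2-en-1-ol | C=CC(O)c1ccc(OCc2ccccc2)cc1 | intermediate
4 | (1S)-1-[4-(benzyloxy)phenyl]prop-2-en-1-ol | C=C[C@H](O)c1ccc(OCc2ccccc2)cc1 | intermediate
5 | acryloyl chloride | C=CC(=O)Cl | starting material
6 | (1S)-1-[4-(benzyloxy)phenyl]prop-2-en-1-yl prop-2-enoate | C=CC(=O)O[C@@H](C=C)c1ccc(OCc2ccccc2)cc1 | intermediate
7 | (5S)-5-[4-(benzyloxy)phenyl]furan-2(5H)-one | O=C1O[C@H](c2ccc(OCc3ccccc3)cc2)C=C1 | intermediate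
8 | chloromethyl (trimethylsilyl)methyl sulfide | C[Si](C)(C)CSCCl | starting material
9 | thioformaldehyde S-methylide (thiocarbonyl ylide, formed in the flask) | C=[S+][CH2-] | intermediate
10 | (3S,3aS,6aR)-3-[4-(benzyloxy)phenyl]tetrahydro-1H-thieno[3,4-c]furan-1-one (cis-fused thiolane lactone, aryl on the face opposite the thiolane) | O=C1O[C@H](c2ccc(OCc3ccccc3)cc2)[C@H]2CSC[C@@H]12 | intermediate
11 | (3R,4S,5S)-5-[4-(benzyloxy)phenyl]-3,4-dimethyloxolan-2-one | C[C@@H]1[C@H](C)[C@@H](c2ccc(OCc3ccccc3)cc2)OC1=O | intermediate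
12 | (3R,4S,5S)-5-[4-(benzyloxy)phenyl]-3,4-dimethyloxolan-2-ol (both anomers) | C[C@@H]1[C@H](C)[C@@H](c2ccc(OCc3ccccc3)cc2)OC1O | intermediate
13 | (3R,4S,5S)-5-[4-(benzyloxy)phenyl]-3,4-dimethyloxolan-2-yl acetate (both anomers) | C[C@@H]1[C@H](C)[C@@H](c2ccc(OCc3ccccc3)cc2)OC1OC(C)=O | intermediate
14 | [2-(benzyloxy)phenyl]acetic acid | OC(=O)Cc1ccccc1OCc1ccccc1 | starting material
15 | (4R)-4-benzyl-1,3-oxazolidin-2-one | O=C1N[C@H](Cc2ccccc2)CO1 | starting material
16 | [2-(benzyloxy)phenyl]acetic pivalic anhydride (formed in the flask) | CC(C)(C)C(=O)OC(=O)Cc1ccccc1OCc1ccccc1 | intermediate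
17 | (4R)-4-benzyl-3-{[2-(benzyloxy)phenyl]acetyl}-1,3-oxazolidin-2-one | O=C(Cc1ccccc1OCc1ccccc1)N1[C@H](Cc2ccccc2)COC1=O | intermediate
18 | 1-(benzyloxy)-4-(bromomethyl)benzene | BrCc1ccc(OCc2ccccc2)cc1 | starting material
19 | sodium Z-enolate of 17 (formed in the flask) | [Na+].[O-]/C(=C\c1ccccc1OCc1ccccc1)N1[C@H](Cc2ccccc2)COC1=O | intermediate
20 | (4R)-4-benzyl-3-{(2R)-2-[2-(benzyloxy)phenyl]-3-[4-(benzyloxy)phenyl]propanoyl}-1,3-oxazolidin-2-one | O=C([C@H](Cc1ccc(OCc2ccccc2)cc1)c1ccccc1OCc1ccccc1)N1[C@H](Cc2ccccc2)COC1=O | intermediate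
21 | (2R)-2-[2-(benzyloxy)phenyl]-3-[4-(benzyloxy)phenyl]propan-1-ol | OC[C@H](Cc1ccc(OCc2ccccc2)cc1)c1ccccc1OCc1ccccc1 | intermediate
22 | (2R)-2-[2-(benzyloxy)phenyl]-3-[4-(benzyloxy)phenyl]propyl 4-methylbenzenesulfonate | Cc1ccc(cc1)S(=O)(=O)OC[C@H](Cc1ccc(OCc2ccccc2)cc1)c1ccccc1OCc1ccccc1 | intermediate
23 | 1-(benzyloxy)-2-{(2R)-1-[4-(benzyloxy)phenyl]propan-2-yl}benzene | C[C@H](Cc1ccc(OCc2ccccc2)cc1)c1ccccc1OCc1ccccc1 | intermediate
24 | oxocarbenium ion from 13 (O1=C2 cation; C3, C4, C5 as in 13; formed in the flask) | C[C@@H]1[C@H](C)[C@@H](c2ccc(OCc3ccccc3)cc2)[O+]=C1 | intermediate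
25 | (2R,3R,4S,5S)-2-{4-(benzyloxy)-3-[(2R)-1-[4-(benzyloxy)phenyl]propan-2-yl]phenyl}-5-[4-(benzyloxy)phenyl]-3,4-dimethyloxolane | C[C@@H]1[C@H](C)[C@@H](c2ccc(OCc3ccccc3)cc2)O[C@H]1c1ccc(OCc2ccccc2)c([C@H](C)Cc2ccc(OCc3ccccc3)cc2)c1 | intermediate
26 | (2R,3R,4S,5S)-2-{4-hydroxy-3-[(2R)-1-(4-hydroxyphenyl)propan-2-yl]phenyl}-5-(4-hydroxyphenyl)-3,4-dimethyloxolane | C[C@@H]1[C@H](C)[C@@H](c2ccc(O)cc2)O[C@H]1c1ccc(O)c([C@H](C)Cc2ccc(O)cc2)c1 | target

**Step count**
Total: 15 steps. Longest linear sequence: 10 steps (steps 1–8, 14, 15); the arene branch (steps 9–13) joins at step 14.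

**Steps most likely to fail**

Step 5 (cycloaddition). Fluoride may enolise the γ-aryl butenolide toward the 2-oxidofuran before the dipole arrives, which would erode the C5 configuration and shift the double bond out of conjugation; the ylide may also oligomerise, and facial control may be incomplete. The fallback sets out from butenolide 7 and comes back at lactone 11, so that no sulfur is used. Conjugate addition of Me2CuLi (from MeLi and CuBr·SMe2) with Me3SiCl in THF at −78 °C, anti to the aryl group, should give (4S,5S)-5-[4-(benzyloxy)phenyl]-4-methyloxolan-2-one F1. Enolisation with LiN(iPr)2 and methylation with MeI at −78 °C, trans to the C4 methyl, should give (3S,4S,5S)-5-[4-(benzyloxy)phenyl]-3,4-dimethyloxolan-2-one F2. Renewed enolisation with LiN(iPr)2 and kinetic protonation by 2,6-di-tert-butylphenol on the face away from the C4 methyl should invert C3 and deliver the cis-dimethyl lactone 11.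

Step 14 (arylation). C–C bond formation with a mono-alkoxy arene may be slow, so that alkylation ortho to an ether oxygen of the distal ring or on ring A of a second molecule competes; prolonged exposure to BF3 may also open the benzylic C5–O bond. The fallback sets out from lactol 12 and arene 23 and comes back at 25, with the position of the new bond fixed by a carbon–metal bond. Lactol 12 with PhSO2H and CaCl2 in CH2Cl2 should give the anomeric sulfone (3R,4S,5S)-5-[4-(benzyloxy)phenyl]-3,4-dimethyl-2-(phenylsulfonyl)oxolane F3. Arene 23 with N-bromosuccinimide in MeCN at 0 °C should be brominated para to the ether oxygen of ring B to give 1-(benzyloxy)-4-bromo-2-{(2R)-1-[4-(benzyloxy)phenyl]propan-2-yl}benzene F4. Mg in THF should convert it into {4-(benzyloxy)-3-[(2R)-1-[4-(benzyloxy)phenyl]propan-2-yl]phenyl}magnesium bromide F5, and ZnBr2 into {4-(benzyloxy)-3-[(2R)-1-[4-(benzyloxy)phenyl]propan-2-yl]phenyl}zinc bromide F6. In THF at rt the zinc Lewis acid should expel sulfinate from F3 and the aryl group should be delivered to the oxocarbenium ion anti to the C3 methyl, giving 25.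

Step 6 (desulfurisation). C–S hydrogenolysis may stall at a ring-opened thiol, the benzylic lactone C5–O bond may be cleaved reductively, and C3 may epimerise in the basic borohydride medium. The fallback sets out from thiolane lactone 10 and comes back at 25; the oxidation level is lowered before the sulfur is removed, so that the benzylic C–O bond is an ether and no enolisable centre remains. i-Bu2AlH in CH2Cl2 at −78 °C should give (3S,3aS,6aR)-3-[4-(benzyloxy)phenyl]hexahydrothieno[3,4-c]furan-1-ol F7. MeOH with pyridinium 4-methylbenzenesulfonate should give the methyl acetal (3S,3aS,6aR)-3-[4-(benzyloxy)phenyl]-1-methoxyhexahydrothieno[3,4-c]furan F8. Raney Ni in EtOH at rt should then give (3R,4S,5S)-5-[4-(benzyloxy)phenyl]-2-methoxy-3,4-dimethyloxolane F9, which BF3·OEt2 should ionise to the same cation 24 for arylation by 23 under the conditions of step 14, giving 25.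

Further compounds
F1 | step 5 | (4S,5S)-5-[4-(benzyloxy)phenyl]-4-methyloxolan-2-one | O=C1O[C@H](c2ccc(OCc3ccccc3)cc2)[C@@H](C)C1
F2 | step 5 | (3S,4S,5S)-5-[4-(benzyloxy)phenyl]-3,4-dimethyloxolan-2-one | O=C1O[C@H](c2ccc(OCc3ccccc3)cc2)[C@@H](C)[C@@H]1C
F3 | step 14 | (3R,4S,5S)-5-[4-(benzyloxy)phenyl]-3,4-dimethyl-2-(phenylsulfonyl)oxolane (both anomers) | C[C@@H]1[C@H](C)[C@@H](c2ccc(OCc3ccccc3)cc2)OC1S(=O)(=O)c1ccccc1
F4 | step 14 | 1-(benzyloxy)-4-bromo-2-{(2R)-1-[4-(benzyloxy)phenyl]propan-2-yl}benzene | C[C@H](Cc1ccc(OCc2ccccc2)cc1)c1cc(Br)ccc1OCc1ccccc1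
F5 | step 14 | {4-(benzyloxy)-3-[(2R)-1-[4-(benzyloxy)phenyl]propan-2-yl]phenyl}magnesium bromide | C[C@H](Cc1ccc(OCc2ccccc2)cc1)c1cc([Mg]Br)ccc1OCc1ccccc1
F6 | step 14 | {4-(benzyloxy)-3-[(2R)-1-[4-(benzyloxy)phenyl]propan-2-yl]phenyl}zinc bromide | C[C@H](Cc1ccc(OCc2ccccc2)cc1)c1cc([Zn]Br)ccc1OCc1ccccc1
F7 | step 6 | (3S,3aS,6aR)-3-[4-(benzyloxy)phenyl]hexahydrothieno[3,4-c]furan-1-ol | OC1O[C@H](c2ccc(OCc3ccccc3)cc2)[C@H]2CSC[C@@H]12
F8 | step 6 | (3S,3aS,6aR)-3-[4-(benzyloxy)phenyl]-1-methoxyhexahydrothieno[3,4-c]furan | COC1O[C@H](c2ccc(OCc3ccccc3)cc2)[C@H]2CSC[C@@H]12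
F9 | step 6 | (3R,4S,5S)-5-[4-(benzyloxy)phenyl]-2-methoxy-3,4-dimethyloxolane | COC1O[C@H](c2ccc(OCc3ccccc3)cc2)[C@@H](C)[C@H]1C
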